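Numbering: ring A = C1, C14, C13 (C=O), C12, C11 (CH3), C10; tetrahydrofuran = C1, C2, O, C9, C10; oxonane = O, C2 to C9 (C3 CH3, C4 OAc, C6 OAc, C7 CH3/OH); oxepane = C1, C2, C3, O, C16, C15 (CH3), C14.
Enabling feature: in the tetrahydrofuran, C9 bears the ring oxygen and the methylene C8 that leads to carbinol carbon C7. Its neighbour C10 is allylic to the ring A alkene C11=C12. C9–C10 is therefore the bond between a ring A allyl radical and the β-carbon of an (E)-β-alkoxy enone carried by O–C2.
Cuts, last bond first: C13=O (allylic C–H oxidation); C6–C7 (pinacol, opens the oxonane); C4–C5 (acetate aldol); C9–C10 (radical closure, opens the tetrahydrofuran); O–C9 (oxa-Michael); O–C3 (epoxide opening, opens the oxepane); C2–C3 (Grignard); C1–C10 and C13–C14 (Diels–Alder, opens ring A).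
Forward ring order: ring A (built on a δ-lactone that already holds C2, C16 and C15), then oxepane, tetrahydrofuran, oxonane.
Stereochemistry: C15 comes from methyl (R)-3-hydroxy-2-methylpropanoate. C1 and C14 come from a suprafacial Diels–Alder addition anti to the C15 methyl. C2 and C3 come from a Sharpless epoxidation run as a kinetic resolution, followed by inversion at C3. C9 and C10 are set in the radical closure under control of C1 and C2, C4 by chelation, and C6 and C7 in the pinacol closure.
Key step: step 15

Assumption: C10 of the ring A intermediates before the key step is drawn as one epimer (endo adduct, inverted on bromination). Its configuration, and the position of the bromide within the allyl system, have no consequence because the radical closure erases both. All other centres have the spatial arrangement of the target.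

Step 1
Reactants: 1 methyl (R)-3-hydroxy-2-methylpropanoate
Product: 2 methyl (R)-3-(tert-butyldimethylsilyloxy)-2-methylpropanoate
Conditions: TBSCl, imidazole, CH2Cl2, 0 °C to rt
Reagents that add atoms: tert-butyldimethylsilyl chloride, CC(C)(C)[Si](C)(C)Cl
Why: Standard silyl ether formation masks the future C16 hydroxyl and does not touch the C15 stereocentre.

Step 2
Reactants: 2 methyl (R)-3-(tert-butyldimethylsilyloxy)-2-methylpropanoate
Product: 3 (R)-3-(tert-butyldimethylsilyloxy)-2-methylpropanal
Conditions: iBu2AlH (1.05 equiv), CH2Cl2, −78 °C; aq. potassium sodium tartrate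
Reagents that add atoms: none
Why: Partial ester reduction stops at the tetrahedral aluminate at low temperature and releases the aldehyde (future C14) only on work-up, so C15 should not epimerize.

Step 3
Reactants: 3 (R)-3-(tert-butyldimethylsilyloxy)-2-methylpropanal; 4 methyl 2-[bis(2,2,2-trifluoroethoxy)phosphoryl]acetate
Product: 5 methyl (S,Z)-5-(tert-butyldimethylsilyloxy)-4-methylpent-2-enoate
Conditions: KN(SiMe3)2, 18-crown-6, THF, −78 °C
Reagents that add atoms: none
Why: In the Still–Gennari variant of the Horner–Wadsworth–Emmons olefination the trifluoroethyl phosphonate eliminates under kinetic control, which should give the Z enoate (C1=C14) without loss of C15 integrity.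

Step 4
Reactants: 5 methyl (S,Z)-5-(tert-butyldimethylsilyloxy)-4-methylpent-2-enoate
Product: 7 (S)-5-methyl-5,6-dihydro-2H-pyran-2-one, via hydroxy enoate 6 (not isolated)
Conditions: camphorsulfonic acid (cat.), MeOH, rt
Reagents that add atoms: none
Why: Acid methanolysis of the silyl ether frees the C16 hydroxyl, which lies cis to the ester across the Z alkene and lactonizes spontaneously by transesterification.

Step 5
Reactants: 8 (E)-2-methylbut-2-enal
Product: 9 (E)-tert-butyl(dimethyl)[(2-methylbuta-1,3-dien-1-yl)oxy]silane
Conditions: TBSOTf, Et3N, Et2O, 0 °C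
Reagents that add atoms: tert-butyldimethylsilyl triflate, CC(C)(C)[Si](C)(C)OS(=O)(=O)C(F)(F)F
Why: Soft enolization of the enal at its γ-methyl group with O-silylation (silyl dienol ether formation) gives the 1-siloxy diene, and the E enol ether is the isomer that reaches the s-cis form needed next.

Step 6
Reactants: 7 (S)-5-methyl-5,6-dihydro-2H-pyran-2-one; 9 (E)-tert-butyl(dimethyl)[(2-methylbuta-1,3-dien-1-yl)oxy]silane
Product: 10 cis-fused ring A δ-lactone (8-TBSO-4,7-dimethyl-3,4,4a,5,8,8a-hexahydroisochromen-1-one; H1 and H14 cis on the face of the C15 methyl; C10 OTBS cis to C2)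
Conditions: 9 (3 equiv), BHT (cat.), toluene, 160 °C, sealed tube
Reagents that add atoms: none
Why: In this normal-demand Diels–Alder reaction the terminal siloxy group directs its carbon C10 to the α-carbon C1 of the lactone (ortho orientation), suprafacial addition to the ring-locked Z alkene makes H1 and H14 cis, approach anti to the C15 methyl relates both centres to C15, and the endo mode places the C10 siloxy group cis to C2, a centre that is erased later.

Step 7
Reactants: 10 cis-fused ring A δ-lactone
Product: 11 lactol of 10 (C2 hemiacetal; both anomers)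
Conditions: iBu2AlH, CH2Cl2, −78 °C; aq. potassium sodium tartrate
Reagents that add atoms: none
Why: Partial reduction of a lactone with iBu2AlH stops at the aluminium hemiacetal at low temperature and gives the lactol, with silyl ether and alkene inert.

Step 8
Reactants: 11 lactol of 10; 12 isopropenylmagnesium bromide
Product: 14 (2R)-allylic alcohol (ring A with C1–CH(OH)C(CH3)=CH2; C14–CH(CH3)CH2OH; C10 OTBS), via hydroxy aldehyde 13 (not isolated)
Conditions: 12 (3 equiv), THF, 0 °C to rt
Reagents that add atoms: none
Why: Grignard addition to the hydroxy aldehyde tautomer, which the first equivalent of reagent releases from the lactol, forms C2–C3, and facial control at C2 is not relied on because the 2R epimer drawn is singled out in step 9.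

Step 9
Reactants: 14 (2R)-allylic alcohol (with its C2 epimer)
Product: 15 (2R,3S)-epoxy diol (erythro; oxirane on C3 and C4)
Conditions: Ti(OiPr)4 (cat.), D-(−)-diisopropyl tartrate (cat.), t-BuOOH (1 equiv per 2R epimer), 4 Å molecular sieves, CH2Cl2, −20 °C
Reagents that add atoms: tert-butyl hydroperoxide, CC(C)(C)OO
Why: In the Sharpless asymmetric epoxidation run as a kinetic resolution with the D-(−)-tartrate, the 2R carbinol of a 2-substituted allylic alcohol reacts fast and gives the erythro (2R,3S) epoxy alcohol, so C2 is selected and C3 is set by the catalyst while the 2S epimer and the ring A alkene (no free allylic hydroxyl) stay unchanged.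

Step 10
Reactants: 15 (2R,3S)-epoxy diol
Product: 16 oxepane-fused ring A diol (C2 OH; C3 with CH3 and CH2OH; C10 OTBS)
Conditions: camphorsulfonic acid (cat.), CH2Cl2 (0.005 M), 0 °C to rt
Reagents that add atoms: none
Why: In this acid-catalysed intramolecular epoxide opening (7-exo-tet) the protonated 2,2-disubstituted oxirane is attacked at its tertiary carbon C3 by the C16 hydroxyl held on the same face of ring A, with inversion, which gives the tertiary ether with 3R configuration and frees C4 as a primary alcohol.

Step 11
Reactants: 16 oxepane-fused ring A diol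
Product: 17 C4 TBDPS ether of 16 (C2 OH free)
Conditions: TBDPSCl, imidazole, CH2Cl2, 0 °C
Reagents that add atoms: tert-butyldiphenylsilyl chloride, CC(C)(C)[Si](Cl)(c1ccccc1)c1ccccc1
Why: In this selective silylation the bulky chlorosilane takes the primary C4 hydroxyl and leaves free the C2 hydroxyl, which is flanked by C1 and the quaternary C3.

Step 12
Reactants: 17 C4 TBDPS ether of 16; 18 but-3-yn-2-one
Product: 19 C2 (E)-β-alkoxy enone (O–CH=CH–C(O)CH3 on C2; C10 OTBS; C4 OTBDPS)
Conditions: PMe3 (cat.), CH2Cl2, 0 °C
Reagents that add atoms: none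
Why: The phosphine-catalysed oxa-Michael addition of an alcohol to an ynone tolerates hindered alcohols and gives the E vinylogous ester, which supplies C9, C8, C7 and the C7 methyl.

Step 13
Reactants: 19 C2 (E)-β-alkoxy enone
Product: 20 C10 allylic alcohol
Conditions: HF·pyridine, pyridine, THF, 0 °C
Reagents that add atoms: none
Why: In this selective desilylation buffered HF·pyridine cleaves the secondary allylic TBS ether faster than the TBDPS ether and is mild enough for the vinylogous ester.

Step 14
Reactants: 20 C10 allylic alcohol
Product: 21 oxepane-fused ring A allylic bromide bearing the C2 (E)-β-alkoxy enone (one C10 epimer drawn)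
Conditions: CBr4, PPh3, CH2Cl2, −20 to 0 °C
Reagents that add atoms: carbon tetrabromide, BrC(Br)(Br)Br
Why: The Appel reaction converts the allylic alcohol under neutral conditions by SN2 (inversion, drawn) or SN2' displacement, and neither the epimer nor the regioisomer formed matters for the next step.

Step 15
Reactants: 21 oxepane-fused ring A allylic bromide bearing the C2 (E)-β-alkoxy enone
Product: 22 ring A–tetrahydrofuran–oxepane tricycle with C9 acetonyl arm (C4 OTBDPS)
Conditions: Bu3SnH (1.3 equiv) and AIBN (0.2 equiv) added by syringe pump over 6 h, benzene (0.005 M), reflux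
Reagents that add atoms: none
Why: The tributyltin radical abstracts bromine from either C10 epimer or from the C12 allylic isomer and gives one and the same ring A allyl radical, planar at C10, which adds to the oxygen-bearing carbon C9 of the enone; the α-keto radical at C8 then takes hydrogen from Bu3SnH and carries the chain. The closest known reactions are the tin hydride cyclizations of β-alkoxyacrylates and β-alkoxyvinyl ketones to 2,5-cis-tetrahydrofurans and the cyclizations of allyl radicals onto acrylate-type acceptors. The tetrahydrofuran (C1, C2, O, C9, C10) closes in the 5-exo-trig mode. C10 is controlled by C1, because the three-atom tether C2–O–C9 reaches the planar radical only from the face on which C2 stands, so only the cis-fused bicycle can form. C9 is controlled by C2 and by the shape of that bicycle: in the chair-like transition state the enone arm is pseudo-equatorial and points to the convex face away from ring A, which places C8 cis to C3 (2,5-cis) and trans to C11. The step needs cyclization to outrun hydrogen transfer and bonding through C10 rather than C12, which is secured by the polarity match of the nucleophilic allyl radical with the enone, by the low stationary tin hydride concentration, and by the bridged seven-membered ring that attack through C12 would require.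

Step 16
Reactants: 22 ring A–tetrahydrofuran–oxepane tricycle with C9 acetonyl arm
Product: 23 primary alcohol (C3–CH2OH)
Conditions: HF·pyridine, THF, rt
Reagents that add atoms: none
Why: Fluoride cleavage of the TBDPS ether in an acidic rather than basic medium avoids retro-oxa-Michael opening of the β-alkoxy ketone.

Step 17
Reactants: 23 primary alcohol
Product: 24 C4 aldehyde (C3–CHO)
Conditions: Dess–Martin periodinane, CH2Cl2, rt
Reagents that add atoms: none
Why: Dess–Martin oxidation gives an aldehyde on a quaternary carbon, which cannot epimerize or enolize.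

Step 18
Reactants: 25 S-ethyl ethanethioate
Product: 26 [1-(ethylsulfanyl)ethenyl]oxy(trimethyl)silane
Conditions: LiN(iPr)2, THF, −78 °C; TMSCl
Reagents that add atoms: chlorotrimethylsilane, C[Si](C)(C)Cl
Why: Kinetic enolization of the thioester and O-silylation give the ketene silyl thioacetal that will supply C5 and C6.

Step 19
Reactants: 24 C4 aldehyde; 26 [1-(ethylsulfanyl)ethenyl]oxy(trimethyl)silane
Product: 27 (4S)-β-hydroxy thioester (C4 OH; C5 H2; C6 thioester)
Conditions: MgBr2·OEt2 (3 equiv), CH2Cl2, −20 °C; aq. NH4Cl
Reagents that add atoms: none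
Why: In this chelation-controlled Mukaiyama aldol addition MgBr2 binds the aldehyde oxygen and the oxepane oxygen on C3 in a five-membered chelate, so the nucleophile attacks from the side of the C3 methyl rather than of C2, which sets 4S (C3–O and C4–O syn), and the aldehyde reacts ahead of the methyl ketone.

Step 20
Reactants: 27 (4S)-β-hydroxy thioester
Product: 28 C4 acetate of 27
Conditions: Ac2O, pyridine, DMAP (cat.), CH2Cl2, 0 °C
Reagents that add atoms: acetic anhydride, CC(=O)OC(C)=O
Why: Acetylation of the only free hydroxyl installs the C4 acetate of the target and keeps the alcohol out of the silane reduction that follows.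

Step 21
Reactants: 28 C4 acetate of 27
Product: 29 keto aldehyde (C6 CHO; C7 methyl ketone)
Conditions: Et3SiH, palladium on carbon (Pd/C, 10 %), acetone, rt
Reagents that add atoms: none
Why: The Fukuyama reduction converts the thioester into the aldehyde under neutral conditions that leave ketone, acetate and the trisubstituted alkene alone.

Step 22
Reactants: 29 keto aldehyde
Product: 30 tetracyclic (6S,7S)-diol (oxonane closed; C4 OAc; C13 H2)
Conditions: SmI2 (3 equiv), t-BuOH (2 equiv), THF (0.002 M, slow addition of 29), −78 °C to rt
Reagents that add atoms: none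
Why: In this SmI2-mediated intramolecular ketone–aldehyde pinacol coupling the aldehyde ketyl adds to the samarium-bound ketone while the 2,5-cis tetrahydrofuran holds both arms on one face, and with both oxygens bound to trivalent samarium on the outside of the forming oxonane and C5 antiperiplanar to C8 the (6S,7S) diol should result.

Step 23
Reactants: 30 tetracyclic (6S,7S)-diol
Product: 31 4,6-diacetate (13-deoxy target; C7 OH free)
Conditions: Ac2O, pyridine, DMAP (cat.), CH2Cl2, rt
Reagents that add atoms: acetic anhydride, CC(=O)OC(C)=O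
Why: In this selective acetylation the secondary C6 hydroxyl is acylated and the tertiary C7 hydroxyl is not, and any acetyl migration between O4 and O6 in step 22 is levelled here.

Step 24
Reactants: 31 4,6-diacetate (13-deoxy target)
Product: 32 CNP0212231.3 (target)
Conditions: Rh2(cap)4 (dirhodium tetracaprolactamate, 1 mol %), t-BuOOH (70 % in water, 10 equiv), 1,2-dichloroethane, 40 °C
Reagents that add atoms: tert-butyl hydroperoxide, CC(C)(C)OO
Why: In this rhodium-catalysed allylic oxidation (hydrogen abstraction by the peroxyl radical, then collapse of the allylic peroxide) C13 is the only allylic methylene and the most exposed allylic C–H, so the ketone conjugated with C11=C12 should form while alcohol, acetates, ethers and C14 stay untouched under near-neutral conditions.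

Compound list
1 | methyl (R)-3-hydroxy-2-methylpropanoate | COC(=O)[C@H](C)CO | starting material
2 | methyl (R)-3-(tert-butyldimethylsilyloxy)-2-methylpropanoate | COC(=O)[C@H](C)CO[Si](C)(C)C(C)(C)C | intermediate
3 | (R)-3-(tert-butyldimethylsilyloxy)-2-methylpropanal | O=C[C@H](C)CO[Si](C)(C)C(C)(C)C | intermediate
4 | methyl 2-[bis(2,2,2-trifluoroethoxy)phosphoryl]acetate | COC(=O)CP(=O)(OCC(F)(F)F)OCC(F)(F)F | starting material
5 | methyl (S,Z)-5-(tert-butyldimethylsilyloxy)-4-methylpent-2-enoate | COC(=O)/C=C\[C@H](C)CO[Si](C)(C)C(C)(C)C | intermediate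
6 | methyl (S,Z)-5-hydroxy-4-methylpent-2-enoate (not isolated) | COC(=O)/C=C\[C@H](C)CO | intermediate
7 | (S)-5-methyl-5,6-dihydro-2H-pyran-2-one | O=C1C=C[C@H](C)CO1 | intermediate
8 | (E)-2-methylbut-2-enal | C/C=C(C)/C=O | starting material
9 | (E)-tert-butyl(dimethyl)[(2-methylbuta-1,3-dien-1-yl)oxy]silane | C=C/C(C)=C/O[Si](C)(C)C(C)(C)C | intermediate
10 | cis-fused ring A δ-lactone (endo adduct) | O=C1OC[C@@H](C)[C@@H]2CC=C(C)[C@H](O[Si](C)(C)C(C)(C)C)[C@H]12 | intermediate
11 | lactol of 10 | OC1OC[C@@H](C)[C@@H]2CC=C(C)[C@H](O[Si](C)(C)C(C)(C)C)[C@H]12 | intermediate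
12 | isopropenylmagnesium bromide | C=C(C)[Mg]Br | starting material
13 | open-chain hydroxy aldehyde tautomer of 11 (not isolated) | O=C[C@@H]1[C@@H](CC=C(C)[C@@H]1O[Si](C)(C)C(C)(C)C)[C@H](C)CO | intermediate
14 | (2R)-allylic alcohol | C=C(C)[C@H](O)[C@@H]1[C@@H](CC=C(C)[C@@H]1O[Si](C)(C)C(C)(C)C)[C@H](C)CO | intermediate
15 | (2R,3S)-epoxy diol | C[C@]1(CO1)[C@H](O)[C@@H]2[C@@H](CC=C(C)[C@@H]2O[Si](C)(C)C(C)(C)C)[C@H](C)CO | intermediate
16 | oxepane-fused ring A diol | O[C@@H]1[C@@H]2[C@@H](CC=C(C)[C@@H]2O[Si](C)(C)C(C)(C)C)[C@H](C)CO[C@]1(C)CO | intermediate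
17 | C4 TBDPS ether of 16 | O[C@@H]1[C@@H]2[C@@H](CC=C(C)[C@@H]2O[Si](C)(C)C(C)(C)C)[C@H](C)CO[C@]1(C)CO[Si](c1ccccc1)(c1ccccc1)C(C)(C)C | intermediate
18 | but-3-yn-2-one | CC(=O)C#C | starting material
19 | C2 (E)-β-alkoxy enone, C10 OTBS | CC(=O)/C=C/O[C@@H]1[C@@H]2[C@@H](CC=C(C)[C@@H]2O[Si](C)(C)C(C)(C)C)[C@H](C)CO[C@]1(C)CO[Si](c1ccccc1)(c1ccccc1)C(C)(C)C | intermediate
20 | C10 allylic alcohol | CC(=O)/C=C/O[C@@H]1[C@@H]2[C@@H](CC=C(C)[C@@H]2O)[C@H](C)CO[C@]1(C)CO[Si](c1ccccc1)(c1ccccc1)C(C)(C)C | intermediate
21 | allylic bromide, key-step precursor | CC(=O)/C=C/O[C@@H]1[C@@H]2[C@@H](CC=C(C)[C@H]2Br)[C@H](C)CO[C@]1(C)CO[Si](c1ccccc1)(c1ccccc1)C(C)(C)C | intermediate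
22 | tricycle with C9 acetonyl arm, key-step product | CC(=O)C[C@H]1O[C@@H]2[C@@H]3[C@@H](CC=C(C)[C@@H]31)[C@H](C)CO[C@]2(C)CO[Si](c1ccccc1)(c1ccccc1)C(C)(C)C | intermediate
23 | primary alcohol | CC(=O)C[C@H]1O[C@@H]2[C@@H]3[C@@H](CC=C(C)[C@@H]31)[C@H](C)CO[C@]2(C)CO | intermediate
24 | C4 aldehyde | CC(=O)C[C@H]1O[C@@H]2[C@@H]3[C@@H](CC=C(C)[C@@H]31)[C@H](C)CO[C@]2(C)C=O | intermediate
25 | S-ethyl ethanethioate | CCSC(C)=O | starting material
26 | [1-(ethylsulfanyl)ethenyl]oxy(trimethyl)silane | C=C(O[Si](C)(C)C)SCC | intermediate
27 | (4S)-β-hydroxy thioester | CC(=O)C[C@H]1O[C@@H]2[C@@H]3[C@@H](CC=C(C)[C@@H]31)[C@H](C)CO[C@]2(C)[C@@H](O)CC(=O)SCC | intermediate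
28 | C4 acetate of 27 | CC(=O)C[C@H]1O[C@@H]2[C@@H]3[C@@H](CC=C(C)[C@@H]31)[C@H](C)CO[C@]2(C)[C@@H](OC(C)=O)CC(=O)SCC | intermediate
29 | keto aldehyde | CC(=O)C[C@H]1O[C@@H]2[C@@H]3[C@@H](CC=C(C)[C@@H]31)[C@H](C)CO[C@]2(C)[C@@H](OC(C)=O)CC=O | intermediate
30 | tetracyclic (6S,7S)-diol | CC(=O)O[C@H]1C[C@H](O)[C@@](C)(O)C[C@H]2O[C@@H]3[C@@H]4[C@@H](CC=C(C)[C@@H]42)[C@H](C)CO[C@]13C | intermediate
31 | 4,6-diacetate (13-deoxy target) | CC(=O)O[C@H]1C[C@H](OC(C)=O)[C@@](C)(O)C[C@H]2O[C@@H]3[C@@H]4[C@@H](CC=C(C)[C@@H]42)[C@H](C)CO[C@]13C | intermediate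
32 | CNP0212231.3 | CC(=O)O[C@H]1C[C@H](OC(C)=O)[C@@](C)(O)C[C@H]2O[C@@H]3[C@@H]4[C@@H](C(=O)C=C(C)[C@@H]42)[C@H](C)CO[C@]13C | target

Total step count: 24. Longest linear sequence: 22 (steps 1–4, 6–17, 19–24).

Steps most likely to fail

Step 6.
- What may go wrong: unsaturated δ-lactones are weak dienophiles. The cycloaddition may be so slow that thermal loss of the diene, or erosion of the anti facial selectivity at the temperature needed, takes over.
- Fallback: ring A is built on the same lactone by conjugate addition and metathesis. It sets out from 7. A Morita–Baylis–Hillman-type coupling with methacrolein (Et2AlI, CH2Cl2) gives the α-(1-hydroxy-2-methylallyl) lactone F1, and silylation (TBSOTf, 2,6-lutidine) gives its silyl ether F2. Copper-mediated addition of allylmagnesium bromide (CuBr·SMe2, TMSCl) goes to C14 anti to the C15 methyl. Kinetic protonation of the lactone enolate on the face away from the new allyl group then gives the cis-disubstituted lactone F3. Ring-closing metathesis with the second-generation Grubbs catalyst forms C11=C12 and comes back to the route at 10.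

Step 22.
- What may go wrong: medium-ring strain may let simple reduction of the aldehyde or intermolecular coupling win. The relative configuration at C6 and C7 may also be poorly controlled.

Step 24.
- What may go wrong: hydrogen abstraction at C10–H, at the C11 methyl or next to an ether oxygen may compete, which would lead to transposed or over-oxidized material.
- Fallback: the oxygen is brought to C13 by a polar, regiodefined transposition. It sets out from 31. mCPBA attacks C11=C12 on the open face of ring A (the face of H1, H10 and H14) and gives the epoxide F4. PhSeNa (from PhSeSePh and NaBH4, EtOH) opens it at the less substituted C12 to give the hydroxy selenide F5. Oxidation with H2O2 and syn elimination, possible only toward C13, gives the tertiary allylic alcohol F6. Oxidative transposition with pyridinium chlorochromate comes back to the route at 32.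

Further compounds
F1 | step 6 | (5S)-3-(1-hydroxy-2-methylallyl)-5-methyl-5,6-dihydropyran-2-one (either C10 epimer) | C=C(C)C(O)C1=C[C@H](C)COC1=O
F2 | step 6 | TBS ether of F1 | C=C(C)C(O[Si](C)(C)C(C)(C)C)C1=C[C@H](C)COC1=O
F3 | step 6 | cis-disubstituted lactone (C14 allyl; C1 CH(OTBS)C(CH3)=CH2) | O=C1OC[C@@H](C)[C@H](CC=C)[C@@H]1C(O[Si](C)(C)C(C)(C)C)C(C)=C
F4 | step 24 | 11,12-epoxide of 31 | CC(=O)O[C@H]1C[C@H](OC(C)=O)[C@@](C)(O)C[C@H]2O[C@@H]3[C@@H]4[C@@H](C[C@H]5O[C@@]5(C)[C@@H]42)[C@H](C)CO[C@]13C
F5 | step 24 | C11 hydroxy C12 phenylselenide | CC(=O)O[C@H]1C[C@H](OC(C)=O)[C@@](C)(O)C[C@H]2O[C@@H]3[C@@H]4[C@@H](C[C@H]([Se]c5ccccc5)[C@@](C)(O)[C@@H]42)[C@H](C)CO[C@]13C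
F6 | step 24 | C11 tertiary allylic alcohol (C12=C13) | CC(=O)O[C@H]1C[C@H](OC(C)=O)[C@@](C)(O)C[C@H]2O[C@@H]3[C@@H]4[C@@H](C=C[C@@](C)(O)[C@@H]42)[C@H](C)CO[C@]13C
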